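The pyran ring (ring C) of the lower flavan unit is closed at its C3–C4 bond. C4 is the benzylic carbon on C4a, ortho to ring oxygen O1, and C3 is the carbinol carbon beside aryl-bearing C2; as an alkene this bond joins a styrene to an O1-linked allyl ether. Ring-closing metathesis of an open (S)-1-arylallyl 2-vinylphenyl ether therefore closes ring C in one operation, and hydroboration then sets the 2,3-trans alcohol. The same sequence in the mirror-image series gives the upper unit, whose alkene is turned into a 2,3-cis C4 electrophile. Bromine at C6 of both units, carried from the start, forces the 4→8 Friedel–Crafts union.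

Key step: step 7

Remark: the target is read as ent-epifisetinidol-(4→8)-fisetinidol, upper unit 2S,3S,4S (2,3-cis, 3,4-trans) and lower unit 2R,3S (2,3-trans); the (Sa,Sc,Sc) ligand is assumed to give the (S)-ether 8 and its mirror image the (R)-ether 12, and the two ligands would change places if the sense were the reverse.

Step 1
Reactants: 1 5-bromo-2,4-dihydroxybenzaldehyde
Product: 2 4-(benzyloxy)-5-bromo-2-hydroxybenzaldehyde
Conditions: BnBr (1.05 equiv), NaHCO3, KI (cat.), MeCN, 80 °C
Reagents that add atoms: benzyl bromide, BrCc1ccccc1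
Why: Williamson ether synthesis; the 4-OH, para to the formyl group and free of the hydrogen bond that ties the 2-OH to the carbonyl, is the more acidic hydroxyl and should be alkylated selectively under the weak base.

Step 2
Reactants: 2 4-(benzyloxy)-5-bromo-2-hydroxybenzaldehyde
Product: 3 5-(benzyloxy)-4-bromo-2-ethenylphenol
Conditions: Ph3PCH3Br (2.5 equiv), KOt-Bu (2.5 equiv), THF, 0 °C to rt
Reagents that add atoms: methyltriphenylphosphonium bromide, C[P+](c1ccccc1)(c1ccccc1)c1ccccc1.[Br-]
Why: Wittig methylenation; one equivalent of ylide is spent on the phenol as base and the excess converts the aldehyde into the styrene whose inner carbon becomes C4.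

Step 3
Reactants: 4 3,4-bis(benzyloxy)benzaldehyde
Product: 5 ethyl (E)-3-[3,4-bis(benzyloxy)phenyl]prop-2-enoate
Conditions: (EtO)2P(O)CH2CO2Et, NaH, THF, 0 °C to rt
Reagents that add atoms: triethyl phosphonoacetate, CCOC(=O)CP(=O)(OCC)OCC
Why: Horner–Wadsworth–Emmons olefination, whose stabilised phosphonate anion should give the (E)-enoate.

Step 4
Reactants: 5 ethyl (E)-3-[3,4-bis(benzyloxy)phenyl]prop-2-enoate
Product: 6 (E)-3-[3,4-bis(benzyloxy)phenyl]prop-2-en-1-ol
Conditions: i-Bu2AlH (2.2 equiv), CH2Cl2, −78 °C; aq. potassium sodium tartrate work-up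
Reagents that add atoms: none
Why: 1,2-reduction of the conjugated ester by the aluminium hydride at low temperature should give the (E)-allylic alcohol without touching the alkene or the benzyl ethers.

Step 5
Reactants: 6 (E)-3-[3,4-bis(benzyloxy)phenyl]prop-2-en-1-ol
Product: 7 (E)-3-[3,4-bis(benzyloxy)phenyl]prop-2-en-1-yl methyl carbonate
Conditions: ClCO2Me, pyridine, CH2Cl2, 0 °C
Reagents that add atoms: methyl chloroformate, COC(=O)Cl
Why: O-acylation of the primary allylic alcohol (carbonate formation) installs the leaving group needed for allyl-iridium formation.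

Step 6
Reactants: 3 5-(benzyloxy)-4-bromo-2-ethenylphenol; 7 (E)-3-[3,4-bis(benzyloxy)phenyl]prop-2-en-1-yl methyl carbonate
Product: 8 1-(benzyloxy)-5-{[(1S)-1-[3,4-bis(benzyloxy)phenyl]prop-2-en-1-yl]oxy}-2-bromo-4-ethenylbenzene
Conditions: [Ir(cod)Cl]2 (2 mol %), (Sa,Sc,Sc)-binaphthol-derived N,N-bis(1-phenylethyl)phosphoramidite (4 mol %), n-PrNH2 pre-activation, K3PO4, THF, 50 °C
Reagents that add atoms: none
Why: iridium-catalysed asymmetric allylic substitution (etherification); the phenoxide of 3 attacks the aryl-substituted terminus of the allyl-iridium intermediate, which should give the branched ether, and the chiral phosphoramidite fixes the face of attack and so sets the stereocentre that becomes C2 of the lower unit.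

Step 7
Reactants: 8 1-(benzyloxy)-5-{[(1S)-1-[3,4-bis(benzyloxy)phenyl]prop-2-en-1-yl]oxy}-2-bromo-4-ethenylbenzene
Product: 9 (2S)-7-(benzyloxy)-2-[3,4-bis(benzyloxy)phenyl]-6-bromo-2H-chromene
Conditions: second-generation Grubbs catalyst RuCl2(=CHPh)(PCy3)(H2IMes) (3 mol %), 1,4-benzoquinone (10 mol %), CH2Cl2 (0.01 M), 40 °C
Reagents that add atoms: none
Why: Ring-closing olefin metathesis by the metallacyclobutane mechanism: the ruthenium benzylidene exchanges with one terminal alkene of 8, the new alkylidene adds across the other alkene to give a ruthenacyclobutane, and cycloreversion releases ethene and joins the former allyl-ether CH (C3) to the former styrene CH (C4). The closest known reaction type is the ring-closing metathesis of allyl 2-vinylphenyl ethers, a standard entry to 2H-chromenes. The six-membered ring C closes with the new C3=C4 bond endocyclic, the cis alkene being the only one the ring allows. No stereocentre is created: C2 comes unchanged from step 6, and C3 is set in step 8 under control of C2. The step needs ring closure to beat cross-metathesis and needs the absence of ruthenium hydride double-bond migration, which would turn the allyl ether into an enol ether and erase C2; two unhindered terminal alkenes held ortho on one arene, high dilution and 1,4-benzoquinone as hydride scavenger should secure both.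

Step 8
Reactants: 9 (2S)-7-(benzyloxy)-2-[3,4-bis(benzyloxy)phenyl]-6-bromo-2H-chromene
Product: 11 (2R,3S)-7-(benzyloxy)-2-[3,4-bis(benzyloxy)phenyl]-6-bromochroman-3-ol, via alkylborane 10 (not isolated)
Conditions: BH3·THF, THF, 0 °C to rt; then NaOH (aq), H2O2, 0 °C
Reagents that add atoms: borane (as THF complex, boron only in 10), B; hydrogen peroxide, OO
Why: hydroboration–oxidation; boron adds to C3, the alkene carbon next to the allylic oxygen-bearing C2 and remote from the donor-substituted ring A, on the face opposite the C2 aryl group and is replaced by OH with retention, which should give the 2,3-trans alcohol with C3 set as S under control of C2.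

Step 9
Reactants: 3 5-(benzyloxy)-4-bromo-2-ethenylphenol; 7 (E)-3-[3,4-bis(benzyloxy)phenyl]prop-2-en-1-yl methyl carbonate
Product: 12 1-(benzyloxy)-5-{[(1R)-1-[3,4-bis(benzyloxy)phenyl]prop-2-en-1-yl]oxy}-2-bromo-4-ethenylbenzene
Conditions: [Ir(cod)Cl]2 (2 mol %), (Ra,Rc,Rc)-binaphthol-derived N,N-bis(1-phenylethyl)phosphoramidite (4 mol %), n-PrNH2 pre-activation, K3PO4, THF, 50 °C
Reagents that add atoms: none
Why: the same iridium-catalysed asymmetric allylic etherification as in step 6 with the mirror-image ligand, which should set the stereocentre that becomes C2 (S in the flavan) of the upper unit.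

Step 10
Reactants: 12 1-(benzyloxy)-5-{[(1R)-1-[3,4-bis(benzyloxy)phenyl]prop-2-en-1-yl]oxy}-2-bromo-4-ethenylbenzene
Product: 13 (2R)-7-(benzyloxy)-2-[3,4-bis(benzyloxy)phenyl]-6-bromo-2H-chromene
Conditions: second-generation Grubbs catalyst RuCl2(=CHPh)(PCy3)(H2IMes) (3 mol %), 1,4-benzoquinone (10 mol %), CH2Cl2 (0.01 M), 40 °C
Reagents that add atoms: none
Why: ring-closing metathesis as in step 7 in the mirror-image series, closing ring C of the upper unit without touching C2.

Step 11
Reactants: 13 (2R)-7-(benzyloxy)-2-[3,4-bis(benzyloxy)phenyl]-6-bromo-2H-chromene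
Product: 14 (2S,3R,4S)-7-(benzyloxy)-2-[3,4-bis(benzyloxy)phenyl]-3,6-dibromochroman-4-ol
Conditions: NBS (1.0 equiv), THF/H2O (4:1), 0 °C, dark
Reagents that add atoms: N-bromosuccinimide, O=C1CCC(=O)N1Br; water, O
Why: bromohydrin formation (electrophilic bromohydroxylation); bromine adds to C3 on the face opposite the C2 aryl group and water opens the bromonium ion at benzylic C4, which is stabilised by O7 para and O1 ortho on ring A, anti to bromine, so that the C4 hydroxyl should lie on the face of the aryl group.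

Step 12
Reactants: 14 (2S,3R,4S)-7-(benzyloxy)-2-[3,4-bis(benzyloxy)phenyl]-3,6-dibromochroman-4-ol
Product: 16 (2S,3S,4R)-7-(benzyloxy)-2-[3,4-bis(benzyloxy)phenyl]-6-bromo-4-methoxychroman-3-ol, via epoxide 15 (not isolated)
Conditions: K2CO3 (1.5 equiv), MeOH/THF (3:1), 0 °C to rt
Reagents that add atoms: methanol, CO
Why: intramolecular Williamson closure followed by solvolytic epoxide opening; the C4 alkoxide displaces bromide at C3 with inversion, which puts the C3 oxygen cis to the 2-aryl group (C3 set as S), and methanol then opens the labile epoxide at the doubly oxygen-stabilised benzylic C4 with inversion, a centre whose configuration no longer matters once it is ionised in step 13.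

Step 13
Reactants: 16 (2S,3S,4R)-7-(benzyloxy)-2-[3,4-bis(benzyloxy)phenyl]-6-bromo-4-methoxychroman-3-ol; 11 (2R,3S)-7-(benzyloxy)-2-[3,4-bis(benzyloxy)phenyl]-6-bromochroman-3-ol (3 equiv)
Product: 17 (2S,3S,4S)-7-(benzyloxy)-4-[(2R,3S)-7-(benzyloxy)-2-[3,4-bis(benzyloxy)phenyl]-6-bromo-3-hydroxychroman-8-yl]-2-[3,4-bis(benzyloxy)phenyl]-6-bromochroman-3-ol
Conditions: TMSOTf (0.5 equiv), CH2Cl2, −40 to −20 °C, slow addition of 16 to 11; aq. NaHCO3 work-up, excess 11 recovered
Reagents that add atoms: none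
Why: Lewis acid-mediated Friedel–Crafts alkylation of the kind used for proanthocyanidin interflavan bonds; loss of methanol from C4 of 16 gives a benzylic cation stabilised by O7 and O1, C8 of 11 (the only ring A position flanked by two oxygens now that C6 carries bromine) attacks it on the face opposite the C3 hydroxyl of the 2,3-cis unit, which should set C4 as S (3,4-trans), and the C6 bromine of 16 blocks its own most nucleophilic position against self-condensation.

Step 14
Reactants: 17 (2S,3S,4S)-7-(benzyloxy)-4-[(2R,3S)-7-(benzyloxy)-2-[3,4-bis(benzyloxy)phenyl]-6-bromo-3-hydroxychroman-8-yl]-2-[3,4-bis(benzyloxy)phenyl]-6-bromochroman-3-ol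
Product: 18 (2S,3S,4S)-2-(3,4-dihydroxyphenyl)-4-[(2R,3S)-2-(3,4-dihydroxyphenyl)-3,7-dihydroxychroman-8-yl]chroman-3,7-diol (CNP0189433.2)
Conditions: H2 (1 atm), Pd(OH)2/C, Et3N, THF/MeOH/H2O, rt
Reagents that add atoms: none
Why: catalytic hydrogenolysis should cleave the six benzyl ethers and reduce both aryl bromides to C–H in one operation, the amine taking up HBr, without touching the five stereocentres or the interflavan bond.

Compound list
1 | 5-bromo-2,4-dihydroxybenzaldehyde | O=Cc1cc(Br)c(O)cc1O | starting material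
2 | 4-(benzyloxy)-5-bromo-2-hydroxybenzaldehyde | O=Cc1cc(Br)c(OCc2ccccc2)cc1O | intermediate
3 | 5-(benzyloxy)-4-bromo-2-ethenylphenol | C=Cc1cc(Br)c(OCc2ccccc2)cc1O | intermediate
4 | 3,4-bis(benzyloxy)benzaldehyde | O=Cc1ccc(OCc2ccccc2)c(OCc2ccccc2)c1 | starting material
5 | ethyl (E)-3-[3,4-bis(benzyloxy)phenyl]prop-2-enoate | CCOC(=O)/C=C/c1ccc(OCc2ccccc2)c(OCc2ccccc2)c1 | intermediate
6 | (E)-3-[3,4-bis(benzyloxy)phenyl]prop-2-en-1-ol | OC/C=C/c1ccc(OCc2ccccc2)c(OCc2ccccc2)c1 | intermediate
7 | (E)-3-[3,4-bis(benzyloxy)phenyl]prop-2-en-1-yl methyl carbonate | COC(=O)OC/C=C/c1ccc(OCc2ccccc2)c(OCc2ccccc2)c1 | intermediate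
8 | 1-(benzyloxy)-5-{[(1S)-1-[3,4-bis(benzyloxy)phenyl]prop-2-en-1-yl]oxy}-2-bromo-4-ethenylbenzene | C=Cc1cc(Br)c(OCc2ccccc2)cc1O[C@H](c1ccc(OCc2ccccc2)c(OCc2ccccc2)c1)C=C | intermediate
9 | (2S)-7-(benzyloxy)-2-[3,4-bis(benzyloxy)phenyl]-6-bromo-2H-chromene | Brc1cc2c(cc1OCc1ccccc1)O[C@H](c1ccc(OCc3ccccc3)c(OCc3ccccc3)c1)C=C2 | intermediate
10 | 2,3-trans C3-borane of the lower unit (boron on the face opposite the 2-aryl group), not isolated | Brc1cc2c(cc1OCc1ccccc1)O[C@H](c1ccc(OCc3ccccc3)c(OCc3ccccc3)c1)[C@@H](B)C2 | intermediate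
11 | (2R,3S)-7-(benzyloxy)-2-[3,4-bis(benzyloxy)phenyl]-6-bromochroman-3-ol | Brc1cc2c(cc1OCc1ccccc1)O[C@H](c1ccc(OCc3ccccc3)c(OCc3ccccc3)c1)[C@@H](O)C2 | intermediate
12 | 1-(benzyloxy)-5-{[(1R)-1-[3,4-bis(benzyloxy)phenyl]prop-2-en-1-yl]oxy}-2-bromo-4-ethenylbenzene | C=Cc1cc(Br)c(OCc2ccccc2)cc1O[C@@H](c1ccc(OCc2ccccc2)c(OCc2ccccc2)c1)C=C | intermediate
13 | (2R)-7-(benzyloxy)-2-[3,4-bis(benzyloxy)phenyl]-6-bromo-2H-chromene | Brc1cc2c(cc1OCc1ccccc1)O[C@@H](c1ccc(OCc3ccccc3)c(OCc3ccccc3)c1)C=C2 | intermediate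
14 | (2S,3R,4S)-7-(benzyloxy)-2-[3,4-bis(benzyloxy)phenyl]-3,6-dibromochroman-4-ol | Brc1cc2c(cc1OCc1ccccc1)O[C@@H](c1ccc(OCc3ccccc3)c(OCc3ccccc3)c1)[C@H](Br)[C@H]2O | intermediate
15 | (2S,3S,4S)-7-(benzyloxy)-2-[3,4-bis(benzyloxy)phenyl]-6-bromo-3,4-epoxychromane (epoxide oxygen cis to the 2-aryl group), not isolated | Brc1cc2c(cc1OCc1ccccc1)O[C@@H](c1ccc(OCc3ccccc3)c(OCc3ccccc3)c1)[C@H]3O[C@H]32 | intermediate
16 | (2S,3S,4R)-7-(benzyloxy)-2-[3,4-bis(benzyloxy)phenyl]-6-bromo-4-methoxychroman-3-ol | Brc1cc2c(cc1OCc1ccccc1)O[C@@H](c1ccc(OCc3ccccc3)c(OCc3ccccc3)c1)[C@@H](O)[C@@H]2OC | intermediate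
17 | (2S,3S,4S)-7-(benzyloxy)-4-[(2R,3S)-7-(benzyloxy)-2-[3,4-bis(benzyloxy)phenyl]-6-bromo-3-hydroxychroman-8-yl]-2-[3,4-bis(benzyloxy)phenyl]-6-bromochroman-3-ol | Brc1cc2c(cc1OCc1ccccc1)O[C@@H](c1ccc(OCc3ccccc3)c(OCc3ccccc3)c1)[C@@H](O)[C@@H]2c1c(OCc2ccccc2)c(Br)cc2c1O[C@H](c1ccc(OCc3ccccc3)c(OCc3ccccc3)c1)[C@@H](O)C2 | intermediate
18 | (2S,3S,4S)-2-(3,4-dihydroxyphenyl)-4-[(2R,3S)-2-(3,4-dihydroxyphenyl)-3,7-dihydroxychroman-8-yl]chroman-3,7-diol | Oc1ccc2c(c1)O[C@@H](c1ccc(O)c(O)c1)[C@@H](O)[C@@H]2c1c(O)ccc2c1O[C@H](c1ccc(O)c(O)c1)[C@@H](O)C2 | target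

Total step count: 14. Longest linear sequence: 9 steps (4 → 5 → 6 → 7 → 12 → 13 → 14 → 16 → 17 → 18, that is steps 3, 4, 5, 9, 10, 11, 12, 13 and 14).

Steps most likely to fail

Step 13. C8 of 11 is hindered and weakened by the C6 bromine, so it may attack too slowly. The cation from 16 would then be used up by attack on a ring B position, by oligomerisation through its own free C8, or by loss of the C3 hydrogen to the 3-ketone. The fallback sets out from 11 and 16 and comes back at 18; it replaces the ether nucleophile by a free phenol. The three benzyl ethers of 11 would be cleaved with BCl3 and pentamethylbenzene (CH2Cl2, −78 °C), which spares the aryl bromide, to give (2R,3S)-6-bromo-2-(3,4-dihydroxyphenyl)chroman-3,7-diol F1. Its free 7-hydroxyl makes C8 a smaller and stronger nucleophile than any benzyl ether ring in the flask. An excess of F1 would be condensed with 16 under BF3·OEt2 in dioxane/CH2Cl2 at 0 °C to give the half-protected dimer F2. Hydrogenolysis under the conditions of step 14 (H2, Pd(OH)2/C, Et3N) would convert F2 into 18.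

Step 12. The epoxide may rearrange by hydride shift from C3 to C4 faster than methanol captures C4. A poorly trans-selective bromohydrin formation in step 11 would also leave material that cannot close to the epoxide. The fallback sets out from 13 and comes back at 16 by known flavan chemistry. Hydroboration–oxidation of 13 as in step 8 would give the 2,3-trans alcohol (2S,3R)-7-(benzyloxy)-2-[3,4-bis(benzyloxy)phenyl]-6-bromochroman-3-ol F3. Dess–Martin periodinane would oxidise it to (2S)-7-(benzyloxy)-2-[3,4-bis(benzyloxy)phenyl]-6-bromochroman-3-one F4. LiBH(s-Bu)3 at −78 °C would deliver hydride on the face opposite the 2-aryl group to give the 2,3-cis alcohol (2S,3S)-7-(benzyloxy)-2-[3,4-bis(benzyloxy)phenyl]-6-bromochroman-3-ol F5. DDQ in CH2Cl2/MeOH would then oxidise benzylic C4, and methanol would trap the cation anti to the C3 hydroxyl to give 16.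

Step 6 (and its mirror image, step 9). The electron-rich dialkoxycinnamyl system ionises easily and the product ether can re-enter the allyl-iridium manifold, so enantiomeric purity may erode and the linear ether may form. The fallback sets out from 4 and 3 and comes back at 8 (and at 12); it replaces catalytic asymmetric substitution by a resolved alcohol and an SN2 etherification. Vinylmagnesium bromide would add to 4 to give racemic 1-[3,4-bis(benzyloxy)phenyl]prop-2-en-1-ol F6. Acylation with Candida antarctica lipase B and vinyl acetate should, by the usual preference of this lipase for secondary alcohols, give (R)-1-[3,4-bis(benzyloxy)phenyl]prop-2-en-1-yl acetate F7 and leave (S)-1-[3,4-bis(benzyloxy)phenyl]prop-2-en-1-ol F8. Methanolysis of F7 (K2CO3, MeOH) would give (R)-1-[3,4-bis(benzyloxy)phenyl]prop-2-en-1-ol F9. Mitsunobu reaction of F9 with 3 (PPh3, DIAD, toluene, 0 °C) would give 8 with inversion, and F8 would give 12 in the same way.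

Further compounds
F1 | step 13 | (2R,3S)-6-bromo-2-(3,4-dihydroxyphenyl)chroman-3,7-diol | Brc1cc2c(cc1O)O[C@H](c1ccc(O)c(O)c1)[C@@H](O)C2
F2 | step 13 | (2S,3S,4S)-7-(benzyloxy)-2-[3,4-bis(benzyloxy)phenyl]-6-bromo-4-[(2R,3S)-6-bromo-2-(3,4-dihydroxyphenyl)-3,7-dihydroxychroman-8-yl]chroman-3-ol | Brc1cc2c(cc1OCc1ccccc1)O[C@@H](c1ccc(OCc3ccccc3)c(OCc3ccccc3)c1)[C@@H](O)[C@@H]2c1c(O)c(Br)cc2c1O[C@H](c1ccc(O)c(O)c1)[C@@H](O)C2
F3 | step 12 | (2S,3R)-7-(benzyloxy)-2-[3,4-bis(benzyloxy)phenyl]-6-bromochroman-3-ol | Brc1cc2c(cc1OCc1ccccc1)O[C@@H](c1ccc(OCc3ccccc3)c(OCc3ccccc3)c1)[C@H](O)C2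
F4 | step 12 | (2S)-7-(benzyloxy)-2-[3,4-bis(benzyloxy)phenyl]-6-bromochroman-3-one | Brc1cc2c(cc1OCc1ccccc1)O[C@@H](c1ccc(OCc3ccccc3)c(OCc3ccccc3)c1)C(=O)C2
F5 | step 12 | (2S,3S)-7-(benzyloxy)-2-[3,4-bis(benzyloxy)phenyl]-6-bromochroman-3-ol | Brc1cc2c(cc1OCc1ccccc1)O[C@@H](c1ccc(OCc3ccccc3)c(OCc3ccccc3)c1)[C@@H](O)C2
F6 | step 6 | racemic 1-[3,4-bis(benzyloxy)phenyl]prop-2-en-1-ol | C=CC(O)c1ccc(OCc2ccccc2)c(OCc2ccccc2)c1
F7 | step 6 | (R)-1-[3,4-bis(benzyloxy)phenyl]prop-2-en-1-yl acetate | C=C[C@@H](OC(C)=O)c1ccc(OCc2ccccc2)c(OCc2ccccc2)c1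
F8 | step 6 | (S)-1-[3,4-bis(benzyloxy)phenyl]prop-2-en-1-ol | C=C[C@H](O)c1ccc(OCc2ccccc2)c(OCc2ccccc2)c1
F9 | step 6 | (R)-1-[3,4-bis(benzyloxy)phenyl]prop-2-en-1-ol | C=C[C@@H](O)c1ccc(OCc2ccccc2)c(OCc2ccccc2)c1
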